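## Structural features

The target is an unsymmetrical biflavone with no stereocentre. Flavone 1 (rings A, C, B; 5-hydroxy-7-methoxy on ring A, 4'-methoxy on ring B) and flavone 2 (rings D, E, F; an apigenin unit) are joined by one biaryl bond from C2' of ring B to C8 of ring D. This bond is ortho to the pyranone at C1' and lies between C8a (bearing the ring-E oxygen O1) and the C7 hydroxyl, so the axis has three ortho substituents; no axial descriptor is specified. Ring D is a fully differentiated phloroglucinol: oxygen on C5, C7 and C8a, the carbonyl carbon on C4a, the aryl group on C8, and only C6 unsubstituted. The fragile parts are the free 5,7-dihydroxy-8-aryl chromone, which hot acid can isomerise to the 6-aryl isomer (Wessely–Moser), and the electron-rich rings. Two methyl ethers must coexist with four free phenols, which rules out any late demethylation. The real difficulty is ring D: a biaryl bond to a carbon flanked by two oxygens, and then telling three oxygens apart so that the C8a oxygen closes ring E and C4a, not C6, carries the carbonyl. The key step exploits the fact that the carboxyl carbon on C1' (the future C2 of flavone 1) reaches C8a through a six-membered ring (O–C(=O)–C1'–C2'–C8–C8a). The oxygen can therefore be placed on C8a after the biaryl bond exists; the resulting lactone marks that oxygen as an acyloxy group and is also the activated ester from which flavone 1 is built.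

## Logic of the disconnections

19 ⇒ 18. Cut: the three O–benzyl bonds on the C5, C7 and C4''' oxygens of flavone 2. The phenols are masked as ethers that tolerate strong base, dilute acid and palladium, and are released at the end without acid. The gain is a neutral last step that cannot scramble the 8-aryl flavone. The forward step must leave both pyranone double bonds and both methyl ethers untouched.

18 ⇒ 15 + 16 + a one-carbon carbonyl unit. Cut: C4–C4a, C3–C4 and O1–C2 of ring E. Rings E and F are removed together in a three-component step, and 15 already contains flavone 1 complete. The forward step needs iodine on C4a and nowhere else, carbonyl insertion before alkynyl transfer, and a 6-endo closure. Because the C8a hydroxyl is the only free hydroxyl on ring D, closure can only give the 8-aryl flavone.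

15 ⇒ 14. Cut: O1–C2 of ring C. A 1,3-diketone with an ortho hydroxyl is the classical flavone precursor, and the two ring-A hydroxyls are equivalent, so no regiochemical question arises on ring A. The forward step requires the ring-A hydroxyl, not the ring-D hydroxyl, to end up bonded to this carbon, and requires the C–I bond and the benzyl ethers to survive the acid.

14 ⇒ 12 + 13. Cut: C2–C3 of flavone 1, the bond from the carbonyl carbon on C1' to the methyl carbon of 13. In 12 this carbonyl is an aryl ester held in a lactone, so it is an activated acyl donor, and its opening releases exactly the C8a oxygen as the one free phenol of ring D. The gain is convergence with a commercial, unprotected ring-A ketone. The forward step needs a sufficiently nucleophilic polyanion and enough base to deprotonate the diketone so that the opening cannot reverse.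

12 ⇒ 11. Cut: the C–I bond at the future C4a. At the lactone stage the C8a oxygen is acylated and donates little, so ring D behaves as a resorcinol diether with one position ortho/para to both ethers. The later choice between C4a and C6 is thereby settled before the phenol is freed. The forward step must stop at mono-iodination.

11 ⇒ 10 ⇒ 8 (through 9). Cut: the two O–benzyl bonds, traced back to two O–acyl bonds. Ring D must be electron-poor at the anode and must carry base-stable ethers for the enolate chemistry, so the groups are exchanged once. Saponification opens the lactone as well; the forward step relies on spontaneous reclosure. In 9 the two ortho hydroxyls are related by symmetry, so either gives the same 10.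

8 ⇒ 7. Cut: the O–C8a bond (key disconnection). The third ring-D oxygen is introduced after the biaryl bond, so the coupling only has to make a biaryl with two ortho substituents. The forward step must oxidise the carboxylate and not ring D, and must close at C8a and not at the ipso carbon C8.

7 ⇒ 6 ⇒ 3 + 5. Cut: the ester O–benzyl bond, then the biaryl bond C2'–C8. The acid is unmasked by hydrogenolysis because any basic unmasking would endanger the aryl esters. Hindered pivalates are kept because a less hindered acyl group next to the carboxylate could transfer and close the lactone through the oxygen already present. The coupling must tolerate two aryl esters.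

3 ⇒ 2 ⇒ 1 and 5 ⇒ 4. Cut: the C–B bond and two O–acyl bonds on one side, the ester O–C bond on the other. Both branches end at commercial bromides. The borylation must use a base too weak to cleave aryl esters.

## Other disconnections considered

Alternative 1: The cut goes through two bonds at ring B at once, C2'–C8 and C1'–C2 (the carboxyl carbon that later becomes C2 of flavone 1). In the forward sense an isopropyl Grignard reagent exchanges the iodine of the iodoaryl sulfonate A2 and loss of the sulfonate releases a chloro-methoxy aryne. The hindered aryl Grignard reagent A3 adds at the aryne carbon remote from chlorine, and the new aryl–magnesium bond at C1' is trapped with carbon dioxide to give the acid A1.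
- In its favour: one flask makes the biaryl bond and the carboxyl group, no palladium is needed, and all three ring-D oxygens arrive with the nucleophile, so no C–H oxidation is required. Up to a biaryl acid this is better than the chosen plan in number of operations.
- Against it here: regiocontrol rests on a chlorine at C6' that is not in the target and must be removed by hydrogenolysis before benzyl ethers are introduced. A2 is not commercial, and its iodine must sit between an oxygen and a chlorine, which costs steps of uncertain selectivity. Addition of a 2,6-dialkoxyaryl nucleophile and carboxylation beside the new bulky aryl group are both sterically demanding.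
- Comparison: structurally, the three acetal-protected oxygens of A1 are equivalent; acid would free them and close a chlorinated analogue of 10, so from there the two plans are equal and both use the lactone to tell the oxygens apart. Mechanistically it is polar addition to a distorted aryne against an anodic radical closure; neither makes a stereocentre. In step economy the alternative should be shorter to the lactone and longer by the dechlorination and the preparation of A2, so about equal overall, with the risk shifted from the C–O bond formation to reagent preparation.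

Alternative 2: The cut goes through O1–C2 of both pyranone rings and leads back to the bichalcone A5. In the forward sense A5 is heated with catalytic iodine in DMSO; each ortho hydroxyl adds to its enone and the intermediates are dehydrogenated, which would give A4, a compound identical with 18.
- In its favour: two rings close in one metal-free operation and it ends at the same protected biflavone as the chosen plan. At the ring-closure stage it is better in step economy.
- Against it here: A5 already contains the whole difficulty, namely the biaryl with three ortho substituents and a ring D in which only the C8a hydroxyl is free. Ring B must carry an aldehyde-derived enone and ring D a ketone-derived enone, made by two aldol condensations with different partners that must be kept from crossing. The C8a hydroxyl can add to the β-carbon of the ring-B enone through a six-membered ring (a 6H-benzo[c]chromene) instead of to its own enone. Hot iodine and hydrogen iodide can cleave the C5 benzyl ether or iodinate C6.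
- Comparison: structurally, the chosen plan settles the oxygenation pattern and the differentiation before any pyranone exists, whereas the alternative needs both solved beforehand. Mechanistically it is ionic conjugate addition and iodination–elimination against anodic C–O formation, and needing no electrochemical equipment is a point for the alternative. In step economy it is better at the end, but the way to A5 should be at least as long as the way to 15.

Alternative 3: The cut removes ring D altogether; C8–C8a, C6–C7 and C4a–C8a are formed in one thermal cascade. In the forward sense the cyclobutenone A8 opens to a vinylketene, which adds to the siloxyalkyne A7 in a [2+2] sense; four-electron ring opening, six-electron ring closure and tautomerisation would give the phenol A6.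
- In its favour: no biaryl coupling and no C–H oxidation are needed. Ring D is formed with three different oxygens (free hydroxyl at C8a, silyl ether at C7, ethyl ether at C5) and with a bromide on ring B as the handle for flavone 1. In differentiating the ring-D oxygens it is better than the chosen plan, which needs a saponification and a re-protection.
- Against it here: A7 would have to come from a ring-B ester by ynolate chemistry with alkyllithium reagents that also attack the aryl bromide. A7 and A8 are sensitive. The C5 ethyl ether must be cleaved at the very end beside two methyl ethers that must stay, relying only on chelation to the C4 carbonyl. Both pyranone rings remain to be built, and the ring-B carbon of flavone 1 must be introduced through the bromide beside a hindered phenol.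
- Comparison: structurally, regiochemistry is dictated by the pericyclic sequence and is equal in certainty to the chosen plan. Mechanistically it uses concerted thermal steps with no oxidant or electrode, against a two-electron anodic oxidation. In step economy it is shorter to a differentiated ring D and longer afterwards, so no net gain is expected.

Key step: step 6

Remark: the C2'–C8 axis is drawn without a descriptor, so the target is taken as configurationally unassigned (racemic if rotation should be slow); the route contains no stereocentre.
Remark: the structures of 7 and 8 were checked atom by atom against the target (new oxygen on the future C8a, acyloxy groups on the future C7 and C5) and need no correction; what is tightened is their handling, namely neutral unmasking of the acid and a non-nucleophilic electrolyte.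

## Route

Step 1
Reactants: 1 4-bromoresorcinol (4-bromobenzene-1,3-diol)
Product: 2 4-bromo-1,3-phenylene bis(2,2-dimethylpropanoate)
Conditions: PivCl (2.4 equiv), Et3N (3 equiv), DMAP (5 mol%), CH2Cl2, 0 °C to rt
Reagents that add atoms: pivaloyl chloride, CC(C)(C)C(=O)Cl
Why: Base-mediated O-acylation of both phenols (DMAP-catalysed esterification); the hindered, electron-withdrawing esters make ring D hard to oxidise and are robust enough for two palladium-catalysed steps.

Step 2
Reactants: 2 4-bromo-1,3-phenylene bis(2,2-dimethylpropanoate)
Product: 3 4-(4,4,5,5-tetramethyl-1,3,2-dioxaborolan-2-yl)-1,3-phenylene bis(2,2-dimethylpropanoate)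
Conditions: B2pin2 (1.2 equiv), Pd(dppf)Cl2 (3 mol%), KOAc (3 equiv), 1,4-dioxane, 85 °C
Reagents that add atoms: bis(pinacolato)diboron, CC1(C)OB(OC1(C)C)B1OC(C)(C)C(C)(C)O1
Why: Miyaura borylation of the aryl bromide; acetate is too weak a base to cleave aryl pivalates or to promote homocoupling, and palladium does not insert into the aryl C–O ester bonds.

Step 3
Reactants: 4 2-bromo-4-methoxybenzoic acid
Product: 5 benzyl 2-bromo-4-methoxybenzoate
Conditions: BnBr (1.1 equiv), K2CO3 (1.5 equiv), DMF, rt
Reagents that add atoms: benzyl bromide, BrCc1ccccc1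
Why: SN2 O-alkylation of the carboxylate; the benzyl ester can later be removed by hydrogenolysis without any base, which the aryl pivalates would not tolerate.

Step 4
Reactants: 3 4-(4,4,5,5-tetramethyl-1,3,2-dioxaborolan-2-yl)-1,3-phenylene bis(2,2-dimethylpropanoate); 5 benzyl 2-bromo-4-methoxybenzoate
Product: 6 benzyl 2-[2,4-bis(pivaloyloxy)phenyl]-4-methoxybenzoate
Conditions: Pd(OAc)2 (3 mol%), SPhos (6 mol%), K3PO4 (2 equiv), toluene/H2O (10:1), 70 °C
Reagents that add atoms: none
Why: Suzuki–Miyaura coupling forming the C2'–C8 biaryl bond; each ring brings only one ortho substituent, so the coupling is unhindered, and phosphate in a mostly organic medium should leave the hindered aryl esters and the benzyl ester intact.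

Step 5
Reactants: 6 benzyl 2-[2,4-bis(pivaloyloxy)phenyl]-4-methoxybenzoate
Product: 7 2-[2,4-bis(pivaloyloxy)phenyl]-4-methoxybenzoic acid
Conditions: H2 (1 atm), 10% Pd/C, EtOAc, rt
Reagents that add atoms: none
Why: Hydrogenolysis of the benzyl ester under neutral conditions; nothing else in 6 is reducible, and 7 is taken directly into the electrolysis so that slow transfer of the neighbouring pivaloyl group to the carboxyl group has no time to occur.

Step 6
Reactants: 7 2-[2,4-bis(pivaloyloxy)phenyl]-4-methoxybenzoic acid
Product: 8 9-methoxy-1,3-bis(pivaloyloxy)-6H-benzo[c]chromen-6-one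
Conditions: undivided cell, graphite anode, Pt cathode, constant current (about 5 mA cm−2, 2.5–3 F mol−1), n-Bu4NBF4 (0.1 M), 2,4,6-collidine (1 equiv), MeCN/1,1,1,3,3,3-hexafluoropropan-2-ol (4:1), rt, N2
Reagents that add atoms: none
Why: Collidine gives the carboxylate, which is oxidised at the anode to an aroyloxy radical (a Kolbe-type oxidation without decarboxylation, since aryl carboxyl radicals lose CO2 slowly); the oxygen radical adds to C8a of ring D, a second electron is removed, and loss of the proton restores aromaticity while the fluorinated alcohol is reduced to H2 at the cathode. The closest known reaction type is the anodic dehydrogenative lactonisation of biaryl-2-carboxylic acids to 6H-benzo[c]chromen-6-ones. The ring closes in the six-membered (6-endo) mode onto the ortho carbon, in competition with 5-exo attack at the ipso carbon C8. No stereocentre is formed. The step needs site selectivity (C8a, not C8) and chemoselectivity (carboxylate before arene): the other ortho position carries a pivalate, and because ring D bears acyloxy and not alkoxy groups the spiro radical from ipso attack cannot be oxidised on to a stabilised oxocarbenium ion and should revert, whereas the C8a adduct is drained irreversibly by oxidation and deprotonation. The acyloxy groups also raise the oxidation potential of ring D above that of the carboxylate, and the non-nucleophilic medium keeps the aryl esters from solvolysis by base formed at the cathode.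

Step 7
Reactants: 8 9-methoxy-1,3-bis(pivaloyloxy)-6H-benzo[c]chromen-6-one
Product: 10 1,3-dihydroxy-9-methoxy-6H-benzo[c]chromen-6-one, via trihydroxy acid 9 (not isolated)
Conditions: NaOH (6 equiv), THF/MeOH/H2O, degassed, 40 °C; then 2 M HCl to pH 1, 60 °C
Reagents that add atoms: sodium hydroxide, [Na+].[OH-] (its oxygen enters the carboxyl group of 9 and can remain as the carbonyl oxygen of 10)
Why: Saponification cleaves both pivalates and opens the lactone to the salt of 9; on acidification the 2'-hydroxybiaryl-2-carboxylic acid relactonises (acid-catalysed esterification through a six-membered ring), and since the two ortho hydroxyls of 9 are symmetry-equivalent only one lactone can form.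

Step 8
Reactants: 10 1,3-dihydroxy-9-methoxy-6H-benzo[c]chromen-6-one
Product: 11 1,3-bis(benzyloxy)-9-methoxy-6H-benzo[c]chromen-6-one
Conditions: BnBr (2.4 equiv), K2CO3 (3 equiv), dry DMF, 55 °C
Reagents that add atoms: benzyl bromide, BrCc1ccccc1
Why: Williamson etherification of both phenols; under anhydrous carbonate the lactone stays closed, and the benzyl ethers are stable to the strong base, dilute acid and palladium chemistry ahead.

Step 9
Reactants: 11 1,3-bis(benzyloxy)-9-methoxy-6H-benzo[c]chromen-6-one
Product: 12 1,3-bis(benzyloxy)-4-iodo-9-methoxy-6H-benzo[c]chromen-6-one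
Conditions: NIS (1.05 equiv), TFA (0.2 equiv), MeCN/CH2Cl2 (1:1), 0 °C to rt, dark
Reagents that add atoms: N-iodosuccinimide, O=C1CCC(=O)N1I
Why: Electrophilic aromatic iodination; with the C8a oxygen acylated in the lactone, ring D reacts as a resorcinol dibenzyl ether, and C4 (the future C4a of flavone 2) is ortho to one ether, para to the other and flanked by only one of them, whereas C2 lies between both, the same preference that directs halogenation of 5,7-dialkoxychromones to C8. Ring B is deactivated by its para carbonyl group.

Step 10
Reactants: 12 1,3-bis(benzyloxy)-4-iodo-9-methoxy-6H-benzo[c]chromen-6-one; 13 1-(2,6-dihydroxy-4-methoxyphenyl)ethan-1-one (2',6'-dihydroxy-4'-methoxyacetophenone)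
Product: 14 1-{2-[4,6-bis(benzyloxy)-2-hydroxy-3-iodophenyl]-4-methoxyphenyl}-3-(2,6-dihydroxy-4-methoxyphenyl)propane-1,3-dione
Conditions: 13 (1.5 equiv), LiN(SiMe3)2 (6 equiv), THF, −78 to −10 °C; then 12, −78 °C to rt; 1 M HCl quench at 0 °C
Reagents that add atoms: none
Why: Crossed Claisen condensation: the trilithium salt of 13 is C-acylated by the aryl-ester carbonyl of the lactone, the tetrahedral intermediate expels the ring-D phenoxide (the C8a oxygen), and deprotonation of the new 1,3-diketone by excess base makes the opening irreversible; O-acylation followed by a Baker–Venkataraman acyl shift would lead to the same product. The aryl iodide has no ortho hydrogen and is inert to the amide base.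

Step 11
Reactants: 14 1-{2-[4,6-bis(benzyloxy)-2-hydroxy-3-iodophenyl]-4-methoxyphenyl}-3-(2,6-dihydroxy-4-methoxyphenyl)propane-1,3-dione
Product: 15 2-{2-[4,6-bis(benzyloxy)-2-hydroxy-3-iodophenyl]-4-methoxyphenyl}-5-hydroxy-7-methoxy-4H-chromen-4-one
Conditions: AcOH, H2SO4 (0.5% v/v), 60 °C
Reagents that add atoms: none
Why: Acid-catalysed cyclodehydration of a 1-(2-hydroxyaryl)-1,3-diketone: one of the two equivalent ring-A hydroxyls adds to the ring-B-side carbonyl and loss of water gives the pyranone, leaving the other as the chelated 5-hydroxyl; the aromatic 4-pyranone is the thermodynamic sink, so the reversible hemiketal with the ring-D hydroxyl should drain into it. Dilute acid at moderate temperature is chosen to spare the benzyl ethers and the C–I bond.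

Step 12
Reactants: 15 2-{2-[4,6-bis(benzyloxy)-2-hydroxy-3-iodophenyl]-4-methoxyphenyl}-5-hydroxy-7-methoxy-4H-chromen-4-one; 16 1-(benzyloxy)-4-ethynylbenzene
Product: 18 5,7-bis(benzyloxy)-2-[4-(benzyloxy)phenyl]-8-[2-(5-hydroxy-7-methoxy-4-oxo-4H-chromen-2-yl)-5-methoxyphenyl]-4H-chromen-4-one, via hydroxyaryl ynone 17 (not isolated)
Conditions: 16 (1.5 equiv), CO (5 bar), PdCl2(dppf) (5 mol%), Et2NH/DMF (1:3), 90 °C
Reagents that add atoms: carbon monoxide, [C-]#[O+]
Why: Carbonylative Sonogashira coupling with annulation of an ortho-iodophenol: the C–I bond adds oxidatively to zerovalent palladium, CO inserts to give the aroyl-palladium species (favoured on this electron-rich, doubly ortho-substituted ring), and coupling with the acetylide gives ynone 17; diethylamine then adds to the ynone and the C8a hydroxyl displaces it in a 6-endo closure that gives the flavone and not the aurone. Only the C8a hydroxyl is free and ortho to the new acyl group, so the 8-aryl flavone must result.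

Step 13
Reactants: 18 5,7-bis(benzyloxy)-2-[4-(benzyloxy)phenyl]-8-[2-(5-hydroxy-7-methoxy-4-oxo-4H-chromen-2-yl)-5-methoxyphenyl]-4H-chromen-4-one
Product: 19 5,7-dihydroxy-8-[2-(5-hydroxy-7-methoxy-4-oxo-4H-chromen-2-yl)-5-methoxyphenyl]-2-(4-hydroxyphenyl)-4H-chromen-4-one (target)
Conditions: H2 (1 atm), 10% Pd/C, THF/MeOH (1:1), rt
Reagents that add atoms: none
Why: Hydrogenolysis of three aryl benzyl ethers under neutral conditions; the methyl ethers and the pyranone double bonds should not be reduced at atmospheric pressure, and the absence of acid avoids Wessely–Moser isomerisation of the 5,7-dihydroxy-8-aryl flavone to its 6-aryl isomer.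

## Compound list

1 | 4-bromoresorcinol (4-bromobenzene-1,3-diol) | Oc1ccc(Br)c(O)c1 | starting material
2 | 4-bromo-1,3-phenylene bis(2,2-dimethylpropanoate) | CC(C)(C)C(=O)Oc1ccc(Br)c(OC(=O)C(C)(C)C)c1 | intermediate
3 | 4-(4,4,5,5-tetramethyl-1,3,2-dioxaborolan-2-yl)-1,3-phenylene bis(2,2-dimethylpropanoate) | CC(C)(C)C(=O)Oc1ccc(B2OC(C)(C)C(C)(C)O2)c(OC(=O)C(C)(C)C)c1 | intermediate
4 | 2-bromo-4-methoxybenzoic acid | COc1ccc(C(=O)O)c(Br)c1 | starting material
5 | benzyl 2-bromo-4-methoxybenzoate | COc1ccc(C(=O)OCc2ccccc2)c(Br)c1 | intermediate
6 | benzyl 2-[2,4-bis(pivaloyloxy)phenyl]-4-methoxybenzoate | COc1ccc(C(=O)OCc2ccccc2)c(-c2ccc(OC(=O)C(C)(C)C)cc2OC(=O)C(C)(C)C)c1 | intermediate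
7 | 2-[2,4-bis(pivaloyloxy)phenyl]-4-methoxybenzoic acid | COc1ccc(C(=O)O)c(-c2ccc(OC(=O)C(C)(C)C)cc2OC(=O)C(C)(C)C)c1 | intermediate
8 | 9-methoxy-1,3-bis(pivaloyloxy)-6H-benzo[c]chromen-6-one | COc1ccc2c(c1)-c1c(OC(=O)C(C)(C)C)cc(OC(=O)C(C)(C)C)cc1OC2=O | intermediate
9 | 4-methoxy-2-(2,4,6-trihydroxyphenyl)benzoic acid (present as its sodium salt) | COc1ccc(C(=O)O)c(-c2c(O)cc(O)cc2O)c1 | intermediate (not isolated)
10 | 1,3-dihydroxy-9-methoxy-6H-benzo[c]chromen-6-one | COc1ccc2c(c1)-c1c(O)cc(O)cc1OC2=O | intermediate
11 | 1,3-bis(benzyloxy)-9-methoxy-6H-benzo[c]chromen-6-one | COc1ccc2c(c1)-c1c(OCc3ccccc3)cc(OCc3ccccc3)cc1OC2=O | intermediate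
12 | 1,3-bis(benzyloxy)-4-iodo-9-methoxy-6H-benzo[c]chromen-6-one | COc1ccc2c(c1)-c1c(OCc3ccccc3)cc(OCc3ccccc3)c(I)c1OC2=O | intermediate
13 | 1-(2,6-dihydroxy-4-methoxyphenyl)ethan-1-one | CC(=O)c1c(O)cc(OC)cc1O | starting material
14 | 1-{2-[4,6-bis(benzyloxy)-2-hydroxy-3-iodophenyl]-4-methoxyphenyl}-3-(2,6-dihydroxy-4-methoxyphenyl)propane-1,3-dione | COc1ccc(C(=O)CC(=O)c2c(O)cc(OC)cc2O)c(-c2c(O)c(I)c(OCc3ccccc3)cc2OCc2ccccc2)c1 | intermediate
15 | 2-{2-[4,6-bis(benzyloxy)-2-hydroxy-3-iodophenyl]-4-methoxyphenyl}-5-hydroxy-7-methoxy-4H-chromen-4-one | COc1ccc(-c2cc(=O)c3c(O)cc(OC)cc3o2)c(-c2c(O)c(I)c(OCc3ccccc3)cc2OCc2ccccc2)c1 | intermediate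
16 | 1-(benzyloxy)-4-ethynylbenzene | C#Cc1ccc(OCc2ccccc2)cc1 | starting material
17 | 2-{2-[4,6-bis(benzyloxy)-3-{3-[4-(benzyloxy)phenyl]prop-2-ynoyl}-2-hydroxyphenyl]-4-methoxyphenyl}-5-hydroxy-7-methoxy-4H-chromen-4-one | COc1ccc(-c2cc(=O)c3c(O)cc(OC)cc3o2)c(-c2c(O)c(C(=O)C#Cc3ccc(OCc4ccccc4)cc3)c(OCc3ccccc3)cc2OCc2ccccc2)c1 | intermediate (not isolated)
18 | 5,7-bis(benzyloxy)-2-[4-(benzyloxy)phenyl]-8-[2-(5-hydroxy-7-methoxy-4-oxo-4H-chromen-2-yl)-5-methoxyphenyl]-4H-chromen-4-one | COc1ccc(-c2cc(=O)c3c(O)cc(OC)cc3o2)c(-c2c(OCc3ccccc3)cc(OCc3ccccc3)c3c(=O)cc(-c4ccc(OCc5ccccc5)cc4)oc23)c1 | intermediate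
19 | 5,7-dihydroxy-8-[2-(5-hydroxy-7-methoxy-4-oxo-4H-chromen-2-yl)-5-methoxyphenyl]-2-(4-hydroxyphenyl)-4H-chromen-4-one | COc1ccc(-c2cc(=O)c3c(O)cc(OC)cc3o2)c(-c2c(O)cc(O)c3c(=O)cc(-c4ccc(O)cc4)oc23)c1 | target

## Step count and least certain steps

Total: 13 steps. Longest linear sequence: 12 steps (from 1 through steps 1, 2 and 4 to 13); the branch from 4 joins at step 4.

Step 6 (key step). The most likely failures are addition of the aroyloxy radical at the ipso carbon with dearomatisation, oxidation of the anisole-type ring B in place of the carboxylate, or transfer of the ortho pivaloyl group to the carboxylate before electrolysis. The last would close the lactone through the oxygen already present and consume 7 without installing the new one. Fallback: a copper-catalysed Hurtley condensation that sets out from 4 and comes back at 10. Acid 4 is heated with phloroglucinol (benzene-1,3,5-triol) and catalytic CuSO4 in aqueous NaOH; a ring carbon of the phloroglucinol anion displaces the bromide ortho to the carboxylate to give 9 in the flask, and acidification lactonises it to 10. All three ring-D oxygens then arrive with the arene, steps 1 to 7 are bypassed, and no compound outside the list is made (F0).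

Step 10. The most likely failure is incomplete acylation by the aggregated trilithium salt, together with reversal of the opening: the liberated ring-D phenoxide re-adds to the new ketone and expels the enolate (retro-Claisen), which would return 12. Fallback: set out from 12 and return at 15 with the ring-D oxygen capped.
- Aminolysis of the lactone with N,O-dimethylhydroxylamine hydrochloride and AlMe3 (CH2Cl2, 0 °C to rt) should give the Weinreb amide 2-[4,6-bis(benzyloxy)-2-hydroxy-3-iodophenyl]-N,4-dimethoxy-N-methylbenzamide F1.
- The free phenol is capped with chloromethyl methyl ether and i-Pr2NEt as the methoxymethyl ether 2-[4,6-bis(benzyloxy)-3-iodo-2-(methoxymethoxy)phenyl]-N,4-dimethoxy-N-methylbenzamide F2.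
- Acylation of the trilithium salt of 13 by F2 gives the capped diketone 1-{2-[4,6-bis(benzyloxy)-3-iodo-2-(methoxymethoxy)phenyl]-4-methoxyphenyl}-3-(2,6-dihydroxy-4-methoxyphenyl)propane-1,3-dione F3, which cannot close back.
- HCl in MeOH at 50 °C then closes ring C and removes the acetal, arriving at 15.

Step 11. The most likely failure is loss or migration of iodine by ipso-protonation of the very electron-rich ring D, and dehydration of the hemiketal formed with the ring-D hydroxyl to a benzo[c]chromene enol ether instead of the pyranone. Fallback: keep iodine out of the acid step altogether, setting out from 11 and returning at 18.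
- Lactone 11 is opened with the trilithium salt of 13 to the iodine-free diketone 1-{2-[2,4-bis(benzyloxy)-6-hydroxyphenyl]-4-methoxyphenyl}-3-(2,6-dihydroxy-4-methoxyphenyl)propane-1,3-dione F4.
- Cyclodehydration in AcOH with catalytic H2SO4 gives 2-{2-[2,4-bis(benzyloxy)-6-hydroxyphenyl]-4-methoxyphenyl}-5-hydroxy-7-methoxy-4H-chromen-4-one F5.
- Hydroxyl-directed ortho-formylation (MgCl2, Et3N, paraformaldehyde, MeCN, reflux) can only occur at the one free position ortho to the C8a hydroxyl and should give the salicylaldehyde 4,6-bis(benzyloxy)-2-hydroxy-3-[2-(5-hydroxy-7-methoxy-4-oxo-4H-chromen-2-yl)-5-methoxyphenyl]benzaldehyde F6.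
- Excess lithium acetylide of 16 (THF, −78 °C) gives the racemic propargylic alcohol 2-{2-[4,6-bis(benzyloxy)-3-{3-[4-(benzyloxy)phenyl]-1-hydroxyprop-2-yn-1-yl}-2-hydroxyphenyl]-4-methoxyphenyl}-5-hydroxy-7-methoxy-4H-chromen-4-one F7.
- MnO2 oxidises F7 to 17, and Et2NH closes 17 to 18. Steps 9 to 12 are bypassed.

Step 12. The most likely failure is alkynyl transfer before CO insertion (leading after cyclisation to a 2-arylbenzofuran), 5-exo closure to an aurone, or inhibition of the catalyst by the chelating 5-hydroxy-4-oxo unit. Fallback: set out from 15 and return at 18 by the chalcone route.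
- Stille coupling of 15 with tributyl(1-ethoxyvinyl)stannane (Pd(PPh3)4, toluene, 100 °C) gives the enol ether 2-{2-[4,6-bis(benzyloxy)-3-(1-ethoxyethenyl)-2-hydroxyphenyl]-4-methoxyphenyl}-5-hydroxy-7-methoxy-4H-chromen-4-one F8.
- Aqueous HCl hydrolyses F8 to the methyl ketone 2-{2-[3-acetyl-4,6-bis(benzyloxy)-2-hydroxyphenyl]-4-methoxyphenyl}-5-hydroxy-7-methoxy-4H-chromen-4-one F9.
- Claisen–Schmidt condensation with 4-(benzyloxy)benzaldehyde (KOH, EtOH/THF, rt) gives the chalcone 2-{2-[4,6-bis(benzyloxy)-3-{(2E)-3-[4-(benzyloxy)phenyl]prop-2-enoyl}-2-hydroxyphenyl]-4-methoxyphenyl}-5-hydroxy-7-methoxy-4H-chromen-4-one F10.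
- Catalytic I2 in DMSO at 120 °C closes and dehydrogenates F10 to 18.

## Further compounds

F0 | step 6 | none | none
F1 | step 10 | 2-[4,6-bis(benzyloxy)-2-hydroxy-3-iodophenyl]-N,4-dimethoxy-N-methylbenzamide | COc1ccc(C(=O)N(C)OC)c(-c2c(O)c(I)c(OCc3ccccc3)cc2OCc2ccccc2)c1
F2 | step 10 | 2-[4,6-bis(benzyloxy)-3-iodo-2-(methoxymethoxy)phenyl]-N,4-dimethoxy-N-methylbenzamide | COc1ccc(C(=O)N(C)OC)c(-c2c(OCOC)c(I)c(OCc3ccccc3)cc2OCc2ccccc2)c1
F3 | step 10 | 1-{2-[4,6-bis(benzyloxy)-3-iodo-2-(methoxymethoxy)phenyl]-4-methoxyphenyl}-3-(2,6-dihydroxy-4-methoxyphenyl)propane-1,3-dione | COc1ccc(C(=O)CC(=O)c2c(O)cc(OC)cc2O)c(-c2c(OCOC)c(I)c(OCc3ccccc3)cc2OCc2ccccc2)c1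
F4 | step 11 | 1-{2-[2,4-bis(benzyloxy)-6-hydroxyphenyl]-4-methoxyphenyl}-3-(2,6-dihydroxy-4-methoxyphenyl)propane-1,3-dione | COc1ccc(C(=O)CC(=O)c2c(O)cc(OC)cc2O)c(-c2c(O)cc(OCc3ccccc3)cc2OCc2ccccc2)c1
F5 | step 11 | 2-{2-[2,4-bis(benzyloxy)-6-hydroxyphenyl]-4-methoxyphenyl}-5-hydroxy-7-methoxy-4H-chromen-4-one | COc1ccc(-c2cc(=O)c3c(O)cc(OC)cc3o2)c(-c2c(O)cc(OCc3ccccc3)cc2OCc2ccccc2)c1
F6 | step 11 | 4,6-bis(benzyloxy)-2-hydroxy-3-[2-(5-hydroxy-7-methoxy-4-oxo-4H-chromen-2-yl)-5-methoxyphenyl]benzaldehyde | COc1ccc(-c2cc(=O)c3c(O)cc(OC)cc3o2)c(-c2c(O)c(C=O)c(OCc3ccccc3)cc2OCc2ccccc2)c1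
F7 | step 11 | 2-{2-[4,6-bis(benzyloxy)-3-{3-[4-(benzyloxy)phenyl]-1-hydroxyprop-2-yn-1-yl}-2-hydroxyphenyl]-4-methoxyphenyl}-5-hydroxy-7-methoxy-4H-chromen-4-one (racemic) | COc1ccc(-c2cc(=O)c3c(O)cc(OC)cc3o2)c(-c2c(O)c(C(O)C#Cc3ccc(OCc4ccccc4)cc3)c(OCc3ccccc3)cc2OCc2ccccc2)c1
F8 | step 12 | 2-{2-[4,6-bis(benzyloxy)-3-(1-ethoxyethenyl)-2-hydroxyphenyl]-4-methoxyphenyl}-5-hydroxy-7-methoxy-4H-chromen-4-one | COc1ccc(-c2cc(=O)c3c(O)cc(OC)cc3o2)c(-c2c(O)c(C(=C)OCC)c(OCc3ccccc3)cc2OCc2ccccc2)c1
F9 | step 12 | 2-{2-[3-acetyl-4,6-bis(benzyloxy)-2-hydroxyphenyl]-4-methoxyphenyl}-5-hydroxy-7-methoxy-4H-chromen-4-one | COc1ccc(-c2cc(=O)c3c(O)cc(OC)cc3o2)c(-c2c(O)c(C(C)=O)c(OCc3ccccc3)cc2OCc2ccccc2)c1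
F10 | step 12 | 2-{2-[4,6-bis(benzyloxy)-3-{(2E)-3-[4-(benzyloxy)phenyl]prop-2-enoyl}-2-hydroxyphenyl]-4-methoxyphenyl}-5-hydroxy-7-methoxy-4H-chromen-4-one | COc1ccc(-c2cc(=O)c3c(O)cc(OC)cc3o2)c(-c2c(O)c(C(=O)/C=C/c3ccc(OCc4ccccc4)cc3)c(OCc3ccccc3)cc2OCc2ccccc2)c1
A1 | alternative 1 | 2-chloro-4-methoxy-6-[2,4,6-tris(methoxymethoxy)phenyl]benzoic acid | COc1cc(Cl)c(C(=O)O)c(-c2c(OCOC)cc(OCOC)cc2OCOC)c1
A2 | alternative 1 | 3-chloro-2-iodo-5-methoxyphenyl 4-chlorobenzenesulfonate | COc1cc(Cl)c(I)c(OS(=O)(=O)c2ccc(Cl)cc2)c1
A3 | alternative 1 | [2,4,6-tris(methoxymethoxy)phenyl]magnesium bromide | COCOc1cc(OCOC)c([Mg]Br)c(OCOC)c1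
A4 | alternative 2 | 5,7-bis(benzyloxy)-2-[4-(benzyloxy)phenyl]-8-[2-(5-hydroxy-7-methoxy-4-oxo-4H-chromen-2-yl)-5-methoxyphenyl]-4H-chromen-4-one (identical with 18) | COc1ccc(-c2cc(=O)c3c(O)cc(OC)cc3o2)c(-c2c(OCc3ccccc3)cc(OCc3ccccc3)c3c(=O)cc(-c4ccc(OCc5ccccc5)cc4)oc23)c1
A5 | alternative 2 | (2E)-3-{2-[4,6-bis(benzyloxy)-3-{(2E)-3-[4-(benzyloxy)phenyl]prop-2-enoyl}-2-hydroxyphenyl]-4-methoxyphenyl}-1-(2,6-dihydroxy-4-methoxyphenyl)prop-2-en-1-one | COc1ccc(/C=C/C(=O)c2c(O)cc(OC)cc2O)c(-c2c(O)c(C(=O)/C=C/c3ccc(OCc4ccccc4)cc3)c(OCc3ccccc3)cc2OCc2ccccc2)c1
A6 | alternative 3 | 2-(2-bromo-5-methoxyphenyl)-5-ethoxy-3-(triisopropylsilyloxy)phenol | CCOc1cc(O)c(-c2cc(OC)ccc2Br)c(O[Si](C(C)C)(C(C)C)C(C)C)c1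
A7 | alternative 3 | {[(2-bromo-5-methoxyphenyl)ethynyl]oxy}tri(propan-2-yl)silane | COc1ccc(Br)c(C#CO[Si](C(C)C)(C(C)C)C(C)C)c1
A8 | alternative 3 | 3-ethoxycyclobut-2-en-1-one | CCOC1=CC(=O)C1
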